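The oxirane is disconnected at its O–C1 bond (heptane numbering: C1 is the ring CHBr, C2 the ring CH that carries the chain, C3 the exocyclic CBr2). The contiguous C1–C2–C3 unit then maps onto the CHBr2, C=O and CBr2 carbons of 1,1,3,3-tetrabromoheptan-2-one, a ketone without any stereocentre in which only the carbonyl carbon is prochiral. In one flask, an oxazaborolidine-catalysed hydride transfer fixes C2 as S, and cold aqueous carbonate releases the carbinolate, which expels one C1 bromide, closes the three-membered ring and sets C1 with bromine trans to the chain. The ketone is reached in a single step from heptan-2-one and bromine.

Key step: step 2

Structure check: the target is the trans-oxirane, with C1 (ring CHBr) R and C2 S, which is (2R,3S)-2-bromo-3-(1,1-dibromopentyl)oxirane in ring numbering. The carbinol that leads to it is the 2S alcohol, because the C2–O bond is retained and the CIP order O > C3 > C1 > H does not change on closure.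

Remark (assumption): toward the oxazaborolidine, the hydrogen-free CBr2Bu flank is taken to behave as the large carbonyl substituent, as a trihalomethyl group does, and CHBr2 as the small one. On this basis the (R)-catalyst is chosen for the (S)-carbinol. Should the sense prove opposite, the (S)-catalyst would be used and nothing else changes.

Step 1
Reactants: 1 heptan-2-one; 2 bromine
Product: 3 1,1,3,3-tetrabromoheptan-2-one
Conditions: Br2 (4.1 equiv), AcOH, cat. 48% aq. HBr, 0 → 45 °C, dark; NaHSO3 wash; vacuum distillation or silica
Reagents that add atoms: bromine, BrBr
Why: Acid-catalysed α-bromination of a ketone through its enols, made reversible by HBr so that the bromine distribution should settle on two bromines per α-carbon as in the preparation of 1,1,3,3-tetrabromoacetone, while a third bromine on C1 is not expected under acid because the CHBr2 ketone enolises very slowly; no stereocentre is formed.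

Step 2
Reactants: 3 1,1,3,3-tetrabromoheptan-2-one
Product: 6 (2R,3S)-2-bromo-3-(1,1-dibromopentyl)oxirane, via (S)-carbinol catechol borate 4 (not isolated), via (2S)-1,1,3,3-tetrabromoheptan-2-ol 5 (not isolated)
Conditions: (R)-Me-CBS (0.2 equiv), catecholborane (1.5 equiv), toluene, −78 → −40 °C, Ar; then 1 M aq. K2CO3 (excess), 0 °C, two-phase, short contact; toluene layer dried over K2CO3, filtered through Et3N-deactivated silica (pentane), concentrated below 0 °C
Reagents that add atoms: none
Why: The oxazaborolidine binds catecholborane at nitrogen and ketone 3 at its ring boron through the carbonyl lone pair on the side of the smaller CHBr2 flank, and hydride then crosses a six-membered transition state to the Re face of C2, giving the S borate 4. This is a CBS reduction, whose closest precedent is the catecholborane variant for trihalomethyl ketones, where the fully halogenated carbon acts as the large group; the second stage is the halohydrin-to-epoxide closure known for dihalomethyl carbinolates. Carbonate hydrolyses the B–O bond of 4, takes catechol and borate into the water layer and deprotonates the acidified carbinol 5, whose alkoxide displaces one C1 bromide by intramolecular SN2, so that the oxirane closes in the 3-exo-tet mode through the new O–C1 bond. C2 is set by the catalyst and keeps its C–O bond afterwards, whereas C1 is set by the substrate: backside attack inverts C1, and the transition state that leaves the remaining bromine next to H on C2 instead of next to the CBr2Bu group is the less crowded one, which leads to the trans (1R,2S) oxirane. The step needs face selectivity at C2, secured by the size gap between the hydrogen-free CBr2Bu flank and the CHBr2 flank, site selectivity for C1 over C3, secured because C1 is a CH carbon while C3 is fully substituted, and trans selectivity, secured by the same bulk. No base is present while the enolisable ketone is, which shuts out Favorskii and haloform-type cleavage, and the cold two-phase closure keeps the bromo-oxirane in toluene, apart from hydroxide and catecholate.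

Compound list
1 | heptan-2-one | CCCCCC(C)=O | starting material
2 | bromine | BrBr | starting material
3 | 1,1,3,3-tetrabromoheptan-2-one | CCCCC(Br)(Br)C(=O)C(Br)Br | intermediate
4 | 2-{[(2S)-1,1,3,3-tetrabromoheptan-2-yl]oxy}-1,3,2-benzodioxaborole | CCCCC(Br)(Br)[C@@H](OB1Oc2ccccc2O1)C(Br)Br | intermediate
5 | (2S)-1,1,3,3-tetrabromoheptan-2-ol | CCCCC(Br)(Br)[C@@H](O)C(Br)Br | intermediate
6 | (2R,3S)-2-bromo-3-(1,1-dibromopentyl)oxirane, trans | CCCCC(Br)(Br)[C@H]1O[C@@H]1Br | target

Total step count: 2
Longest linear sequence: 2 steps

Points most likely to fail. The route has only two steps, so step 2 is entered twice, once for each of the two independent processes that can fail in it.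

1. Step 2, reduction stage: the catalyst may discriminate poorly between two flanks that are both brominated and both branched, or hydride transfer to the crowded carbonyl may be sluggish, so that the carbinol forms with low enantiomeric purity. The fallback replaces asymmetric induction by resolution and sets out from ketone 3. Borane–dimethyl sulfide in THF at 0 °C, followed by a methanol quench, should give racemic 1,1,3,3-tetrabromoheptan-2-ol F1, a stable alcohol that can be purified on silica. Preparative chromatography on a polysaccharide-based chiral stationary phase then separates the enantiomers, the absolute configuration being assigned by vibrational circular dichroism or by anomalous-dispersion X-ray analysis. (2R)-1,1,3,3-Tetrabromoheptan-2-ol F2 is set aside, and the S enantiomer is compound 5, where the fallback comes back to the route. Compound 5 in toluene is then closed with cold aqueous potassium carbonate as in the second stage of step 2, now without catechol present.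

2. Step 2, closure stage: the bromo-oxirane may be lost during the aqueous basic stage by hydrolysis, by attack of catecholate at the interface or by rearrangement to the α-bromo aldehyde, or closure may stay incomplete at carbonate pH. The fallback unmasks the alkoxide without water or Brønsted base and sets out from compound 5. Compound 5 is obtained in isolated form by ending the reduction with a methanol quench and chromatographing on silica, which retains catechol and the amino alcohol. Neutral silylation with N,O-bis(trimethylsilyl)acetamide in CH2Cl2 should give trimethyl{[(2S)-1,1,3,3-tetrabromoheptan-2-yl]oxy}silane F3. Anhydrous caesium fluoride in acetonitrile at 0 °C then cleaves the Si–O bond, and the caesium alkoxide closes at once by the same 3-exo-tet displacement. Fluorotrimethylsilane escapes as a gas and caesium bromide precipitates, so that filtration and cold evaporation lead back to the route at compound 6.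

3. Step 1: the bromine distribution may not converge on the 1,1,3,3 pattern, through incomplete entry of the second bromine at the hindered C3, uptake of a third bromine at C1 or loss of HBr across C3–C4, leaving a mixture that is hard to separate. The fallback fixes the C1 pattern by C–C bond formation instead of C–H bromination and sets out from methyl hexanoate and dibromomethane. Dibromomethyllithium, generated from dibromomethane and lithium tetramethylpiperidide in THF at −90 °C, adds to methyl hexanoate, and an acidic quench at low temperature should give 1,1-dibromoheptan-2-one F4. Bromine (2 equiv) in acetic acid with catalytic HBr can then enter only at C3, the one α-carbon that still enolises readily, and the fallback returns to the route at compound 3.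

Further compounds
F1 | step 2 | racemic 1,1,3,3-tetrabromoheptan-2-ol | CCCCC(Br)(Br)C(O)C(Br)Br
F2 | step 2 | (2R)-1,1,3,3-tetrabromoheptan-2-ol | CCCCC(Br)(Br)[C@H](O)C(Br)Br
F3 | step 2 | trimethyl{[(2S)-1,1,3,3-tetrabromoheptan-2-yl]oxy}silane | CCCCC(Br)(Br)[C@@H](O[Si](C)(C)C)C(Br)Br
F4 | step 1 | 1,1-dibromoheptan-2-one | CCCCCC(=O)C(Br)Br
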